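Numbering used throughout (lignan convention): the lactone is C9(=O)–O–C7'–C8'–C8; C8 carries the benzylic carbon C7 of ring A, C8' carries the hydroxymethyl carbon C9' (oxygen O9'), and C7' carries ring B.

## The problem

The target 20 is a single γ-butyrolactone with three contiguous stereocentres and no ring fusion to hold them: C8 (S) with the ring A benzyl group, C8' (S) with CH2OH, and C7' (R) with ring B. The C7'/C8' pair is trans, the relaxed arrangement, and both centres can be set together by an aldol–lactonisation. The C8/C8' pair is cis, and C8 sits α to the lactone carbonyl, so it is the epimerisable, contra-thermodynamic centre. It has to be made late, kinetically, and must not meet base afterwards. C8' can direct C8 only through its own substituent, the C9' oxymethyl arm. The molecule is fragile in several ways: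

- both phenols are para to benzylic carbons, so phenoxides can open to quinone methides;
- the benzylic lactone bond C7'–O can ionise in acid (ring A would then close an aryltetralin) or be hydrogenolysed;
- O9' is placed to attack C9 and translactonise under base.

Both aryl groups are the same guaiacyl unit, so C7 and C7' can be told apart only by their oxidation level and by how their rings are protected. The enabling feature is that C7 and O9' are cis on the lactone and linked through C8–C8'–C9'. Ring A can therefore arrive as a benzyl ether on O9', and its benzylic carbon can be bonded to C8 by closing the five-membered ring C7–C8–C8'–C9'–O9', which can only be cis-fused.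

## Retrosynthesis

**Unmasking (20 ⇐ 19 ⇐ 18).** The ring B phenol of 20 is covered as acetate 19. The C7–H and O9'–H bonds of 19 are then replaced by a C7–O9' bond, giving the bicyclic furofuranone 18. The neighbouring cut, direct C7–C8 benzylation of a monocyclic lactone enolate, would place the benzyl group trans to C9'. In 18 the cis relation is a ring fusion and cannot epimerise. The forward reduction must ionise only the C7–O9' ether and not the lactone C7'–O bond. For that reason ring A carries a donor (methoxymethyl ether) and ring B is switched to an acetate. 18 comes from the silyl ether 16 by protecting-group exchange.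

**C7–C8 bond (16 ⇐ 15).** Cutting C7–C8 of 16 and placing a diazo group on C8 gives the monocyclic diazo lactone 15. This one cut removes a ring and two stereocentres, and it turns the ring A benzyl group into an ordinary ether substituent. The forward step is a rhodium carbenoid 1,5 C–H insertion. It must beat 1,2-hydride shift from C8', and the ring fusion should set C8.

**Diazo group (15 ⇐ 13).** The C8=N2 unit is traced to the methylene of lactone 13 by deacylative diazo transfer. The only acidic site of 13 is C8, so no regiochemical question arises. Ring B must carry a base-stable group at this stage, hence the triisopropylsilyl ether rather than the final acetate.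

**Ether bond (13 ⇐ 9 + 12).** Cutting O9'–C7 gives the hydroxymethyl lactone 9 and the benzylic trichloroacetimidate 12. Acid-catalysed imidate transfer is preferred to a Williamson reaction because an O9' alkoxide would attack the lactone carbonyl. The fragment 12 comes from alcohol 11, which comes from aldehyde 10 and ultimately vanillin 1, by acetal protection, reduction and imidate formation.

**Oxidation level of C9' (9 ⇐ 8 ⇐ 7).** The alcohol 9 is taken back to the acid 8 and then to the acyl oxazolidinone 7. No skeletal bond is cut. The forward steps need a reduction that touches a carboxylic acid and leaves a lactone alone, which borane provides.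

**C7'–C8' and C9–O bonds (7 ⇐ 5 + 2).** Cutting the aldol bond C7'–C8' and the lactone C–O bond of 7 gives the succinate mono-imide 5 and the silylated vanillin 2. This is the most simplifying cut of the early part: both stereocentres and the ring arise in one operation under auxiliary control. 5 comes from the oxazolidinone 3 and the acid chloride 4, and 2 from vanillin 1. Vanillin thus supplies both aryl rings.

## Roads not taken

**Alternative 1: oxidative 8–8' dimerisation of ferulic acid.** The cut is the central C8–C8' bond together with both lactone C–O bonds. Two molecules of ferulic acid A1 would be oxidised to phenoxyl radicals. These couple at C8–C8', and the two carboxyl groups add to the quinone methide carbons to give the cis-fused bislactone A2.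

- Merits: A2 already has the cis C8/C8' fusion and exo aryl groups. Hydrogenolysis of one benzylic lactone bond (C7–O) would give the acid A3, and borane reduction of A3 would give 20. That is three steps without protecting groups, and the identical aryl rings of the target suit a dimerisation.
- Weak points: an achiral oxidant gives A2 as a racemate with no handle for absolute control. Radical coupling also divides among 8–8', 8–5' and 8–O–4' modes. The two benzylic lactones of A2 are equivalent, so stopping the hydrogenolysis after one is only statistical. Both free phenols sit para to the bonds that must survive.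
- Comparison: this road is far shorter and would be the better choice for racemic material. The chosen plan accepts about four times the step count and in return gives a single enantiomer and two benzylic C–O bonds that differ by construction (ether on a donor ring against lactone on an acetylated ring).

**Alternative 2: palladium cyclocarbonylation of an anti homopropargylic alcohol.** The cut is C8–C9 and C9–O, the carbonyl coming from CO. The alkynol A4 would be carbonylated with Pd2(dba)3 (zerovalent palladium) and 1,4-bis(diphenylphosphino)butane. Syn addition across C7≡C8 would close the lactone as the (E)-benzylidene compound A5. Hydrogenation of C7=C8 and desilylation would follow.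

- Merits: the lactone ring and its carbonyl are formed catalytically in one step. The alkene geometry is irrelevant once it is hydrogenated, and the overall length is comparable to the chosen plan.
- Weak points: C8 would be set by heterogeneous hydrogenation. Only the adjacent C9' arm favours the required face, while the C7' aryl group shields the opposite face from a 1,3 position. The same catalyst can hydrogenolyse the benzylic lactone bond or move the double bond into the ring. A4 also needs an enantio- and anti-selective allenylmetal addition of its own.
- Comparison: this road is as good in step count and better in atom economy at the ring-forming step. The chosen plan sets against it that C8 is fixed by a cis ring fusion rather than by a facial preference.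

**Alternative 3: auxiliary aldol–lactonisation of a 2-benzylsuccinate.** The cut is C7'–C8' and C9–O, as in the first stage of the chosen plan, but with the ring A benzyl group already on C8. The boron enolate of the mono-imide A6 would add to a silylated vanillin of the type of 2, and the aldolate would close onto the methyl ester to give lactone A7.

- Merits: this is the most convergent road. After one step all carbons and all three stereocentres are in place, and only conversion of the imide to CH2OH and desilylation remain.
- Weak points: A6 must first be made as a single enantiomer with differentiated carboxyl groups, which costs a separate asymmetric step. In A7 the cis C8/C8' pair then has to pass through basic imide cleavage although C8–H is α to the lactone carbonyl and epimerisation to trans relieves strain.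
- Comparison: this road is several steps shorter, and it would be superior if the imide of A7 could be removed without epimerisation. The chosen plan creates C8 last, under neutral conditions, inside a bicycle whose C8 epimer would be trans-fused. After ring opening it uses only acid and near-neutral reagents.

Key step: step 11

Assumption: in 16 the ring A aryl group is drawn endo at C7, the expected kinetic outcome of such closures; the exo epimer would behave identically in step 13, where C7 becomes a methylene group.

## Route

Step 1
Reactants: 1 vanillin
Product: 2 3-methoxy-4-(triisopropylsilyloxy)benzaldehyde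
Conditions: TIPSCl, imidazole, DMF, rt
Reagents that add atoms: chlorotriisopropylsilane, CC(C)[Si](Cl)(C(C)C)C(C)C
Why: Imidazole-promoted silylation of the phenol; the bulky aryl silyl ether is chosen because it should tolerate the hydroperoxide, borane and amide-base steps ahead.

Step 2
Reactants: 3 (R)-4-benzyloxazolidin-2-one; 4 methyl 4-chloro-4-oxobutanoate
Product: 5 methyl 4-[(4R)-4-benzyl-2-oxooxazolidin-3-yl]-4-oxobutanoate
Conditions: n-BuLi, THF, −78 °C; then 4, −78 to 0 °C
Reagents that add atoms: none
Why: N-acylation of the lithiated oxazolidinone by the acid chloride, which is far more electrophilic than the methyl ester at low temperature.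

Step 3
Reactants: 5 methyl 4-[(4R)-4-benzyl-2-oxooxazolidin-3-yl]-4-oxobutanoate; 2 3-methoxy-4-(triisopropylsilyloxy)benzaldehyde
Product: 7 (4R)-4-benzyl-3-{[(2R,3R)-2-[3-methoxy-4-(triisopropylsilyloxy)phenyl]-5-oxotetrahydrofuran-3-yl]carbonyl}oxazolidin-2-one (trans lactone), via syn-aldol hydroxy ester 6 (not isolated)
Conditions: Bu2BOTf, iPr2NEt, CH2Cl2, 0 °C; then 2, −78 °C to rt; pH 7 buffer/MeOH work-up
Reagents that add atoms: none
Why: Evans syn aldol: soft enolisation gives the Z boron enolate of the imide only, and a closed chair transition state with the (R)-benzyl group shielding one face sets C8' and C7' together. The syn aldolate then closes onto the γ-methyl ester (5-exo-trig acyl substitution), which places the aryl and acyl groups trans on the lactone.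

Step 4
Reactants: 7 trans lactone imide
Product: 8 (2R,3R)-2-[3-methoxy-4-(triisopropylsilyloxy)phenyl]-5-oxotetrahydrofuran-3-carboxylic acid
Conditions: LiOH, H2O2, THF/H2O, 0 °C; Na2SO3; then 1 M HCl to pH 3
Reagents that add atoms: hydrogen peroxide (as LiOOH), OO
Why: Hydroperoxide cleavage of the N-acyl oxazolidinone at the exocyclic carbonyl; the peracid is reduced by sulfite, any opened lactone recloses on acidification, and auxiliary 3 is recovered.

Step 5
Reactants: 8 lactone acid
Product: 9 (4S,5R)-4-(hydroxymethyl)-5-[3-methoxy-4-(triisopropylsilyloxy)phenyl]dihydrofuran-2(3H)-one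
Conditions: BH3·SMe2, THF, 0 °C to rt; MeOH quench
Reagents that add atoms: none
Why: Borane reduces a free carboxylic acid through its acyloxyborane much faster than a lactone; no base is present, so neither epimerisation at C8' nor translactonisation is expected.

Step 6
Reactants: 1 vanillin
Product: 10 3-methoxy-4-(methoxymethoxy)benzaldehyde
Conditions: MOMCl, iPr2NEt, CH2Cl2, 0 °C to rt
Reagents that add atoms: chloromethyl methyl ether, COCCl
Why: O-alkylation of the phenol with the α-chloro ether under amine base; the acetal ether keeps ring A electron-rich and is later removed by the same acid that opens the bicycle.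

Step 7
Reactants: 10 3-methoxy-4-(methoxymethoxy)benzaldehyde
Product: 11 [3-methoxy-4-(methoxymethoxy)phenyl]methanol
Conditions: NaBH4, MeOH, 0 °C
Reagents that add atoms: none
Why: Borohydride reduction of the aryl aldehyde; the acetal ether is inert.

Step 8
Reactants: 11 [3-methoxy-4-(methoxymethoxy)phenyl]methanol
Product: 12 3-methoxy-4-(methoxymethoxy)benzyl 2,2,2-trichloroacetimidate
Conditions: Cl3CCN, DBU (10 mol%), CH2Cl2, 0 °C
Reagents that add atoms: trichloroacetonitrile, N#CC(Cl)(Cl)Cl
Why: Base-catalysed addition of the alcohol to the nitrile (trichloroacetimidate formation); the electron-rich imidate is used promptly.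

Step 9
Reactants: 9 hydroxymethyl lactone; 12 trichloroacetimidate
Product: 13 (4S,5R)-4-({[3-methoxy-4-(methoxymethoxy)benzyl]oxy}methyl)-5-[3-methoxy-4-(triisopropylsilyloxy)phenyl]dihydrofuran-2(3H)-one
Conditions: 12 (1.5 equiv), camphorsulfonic acid (10 mol%), CH2Cl2, 0 °C to rt
Reagents that add atoms: none
Why: Acid-catalysed O-benzylation by a trichloroacetimidate, an SN1-type transfer of the stabilised 4-alkoxybenzyl cation as in 4-methoxybenzyl protection. The weakly acidic medium avoids the alkoxide-driven translactonisation that a Williamson etherification of 9 would risk.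

Step 10
Reactants: 13 lactone benzyl ether
Product: 15 (4S,5R)-3-diazo-4-({[3-methoxy-4-(methoxymethoxy)benzyl]oxy}methyl)-5-[3-methoxy-4-(triisopropylsilyloxy)phenyl]dihydrofuran-2(3H)-one, via 3-trifluoroacetyl lactone 14 (not isolated)
Conditions: LiN(SiMe3)2, THF, −78 °C; CF3CO2CH2CF3; then MsN3, Et3N, H2O (1 equiv), MeCN, rt
Reagents that add atoms: methanesulfonyl azide, CS(=O)(=O)N=[N+]=[N-]; 2,2,2-trifluoroethyl trifluoroacetate, O=C(OCC(F)(F)F)C(F)(F)F (its acyl group is carried only by 14)
Why: Deacylative (Regitz-type) diazo transfer: the lactone enolate is trifluoroacetylated at C8, and the activated 1,3-dicarbonyl 14 takes the diazo group from the sulfonyl azide while the trifluoroacetyl group leaves as the N-sulfonyl amide. C8' and C7' are not enolisable here.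

Step 11
Reactants: 15 α-diazo lactone
Product: 16 (1S,2R,5R,6S)-6-[3-methoxy-4-(methoxymethoxy)phenyl]-2-[3-methoxy-4-(triisopropylsilyloxy)phenyl]-3,7-dioxabicyclo[3.3.0]octan-4-one (cis-fused; ring B exo on the lactone ring, ring A endo on the tetrahydrofuran ring; 7S,8R,7'R,8'S in lignan numbering)
Conditions: Rh2(O2CCPh3)4 (1 mol%), CH2Cl2, −20 °C to rt, slow addition of 15
Reagents that add atoms: none
Why: Rh2(O2CCPh3)4, a dirhodium tetracarboxylate of divalent rhodium, takes up the diazo carbon C8 and loses N2 to give an electrophilic carbenoid. The carbenoid inserts into one C7–H bond of the O9' benzyl ether through a three-centre, hydride-transfer-like transition state, forming C7–C8 and releasing the catalyst; the closest known reaction type is the dirhodium-catalysed 1,5 C–H insertion of α-diazo esters and lactones next to an ether oxygen, which gives 2-aryl tetrahydrofurans and furofuranones. The ring closed is the five-membered tetrahydrofuran C7–C8–C8'–C9'–O9' (1,5 insertion), and it can only be cis-fused because a trans-fused bicyclo[3.3.0]octane is far too strained. C8 is therefore controlled by C8': the new bond forms on the face that carries the C9' arm, which is the cis C7/C9' relation of the target. C7 is controlled by the transition state, in which the aryl group should turn away from the carboxylate wall of the catalyst on the convex face and so end up endo; this centre is erased in step 13. The selectivity needed is chemoselectivity for 1,5 insertion over 1,2-hydride shift from C8' (butenolide), oxonium ylide formation at O9' and carbene dimerisation. The substrate secures it with a C7–H bond activated both by the ether oxygen and by the alkoxy-substituted ring A at the ideal distance, while ring B cannot reach C8 without bridging the lactone; the bulky triphenylacetate ligands, low temperature and slow addition work against hydride shift and dimerisation.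

Step 12
Reactants: 16 furofuranone silyl ether
Product: 18 4-[(1S,2R,5R,6S)-6-[3-methoxy-4-(methoxymethoxy)phenyl]-4-oxo-3,7-dioxabicyclo[3.3.0]octan-2-yl]-2-methoxyphenyl acetate, via free ring B phenol 17 (not isolated)
Conditions: Bu4NF, AcOH, THF, 0 °C; then Ac2O, pyridine, DMAP (cat.), 0 °C to rt
Reagents that add atoms: acetic anhydride, CC(=O)OC(C)=O
Why: Fluoride cleavage of the aryl silyl ether and acetylation of the phenol in one flask; acetic acid keeps the phenol protonated so that the 4-hydroxybenzylic lactone is not opened through a quinone methide. The acetate turns ring B from a donor into an electronically neutral aryl group for step 13.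

Step 13
Reactants: 18 furofuranone acetate
Product: 19 4-[(2R,3S,4S)-4-(4-hydroxy-3-methoxybenzyl)-3-(hydroxymethyl)-5-oxotetrahydrofuran-2-yl]-2-methoxyphenyl acetate
Conditions: Et3SiH (5 equiv), CF3CO2H/CH2Cl2 (1:4), 0 °C; NaHCO3 aq/MeOH work-up
Reagents that add atoms: none
Why: Ionic hydrogenation: the acid ionises the C7–O9' bond, a 4-alkoxybenzyl-type ether, and the silane delivers hydride to the C7 cation, while the lactone C7'–O bond is a benzyl-ester-type bond on the acetoxy ring and should not ionise. The same acid removes the methoxymethyl group, with the silane reducing the methoxymethyl cation; C8 is not involved, so the cis relation set by ring fusion is kept.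

Step 14
Reactants: 19 monoacetate
Product: 20 (3S,4S,5R)-3-(4-hydroxy-3-methoxybenzyl)-4-(hydroxymethyl)-5-(4-hydroxy-3-methoxyphenyl)dihydrofuran-2(3H)-one (CNP0329106.3)
Conditions: NH4OAc, MeOH/H2O (4:1), rt
Reagents that add atoms: none
Why: Ammonium acetate-promoted methanolysis of the aryl acetate at near-neutral pH; the lactone, the primary alcohol and the base-sensitive cis C8 centre are left alone.

## Compound list

1 | vanillin | COc1cc(C=O)ccc1O | starting material
2 | 3-methoxy-4-(triisopropylsilyloxy)benzaldehyde | COc1cc(C=O)ccc1O[Si](C(C)C)(C(C)C)C(C)C | intermediate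
3 | (R)-4-benzyloxazolidin-2-one | O=C1N[C@H](Cc2ccccc2)CO1 | starting material
4 | methyl 4-chloro-4-oxobutanoate | COC(=O)CCC(Cl)=O | starting material
5 | methyl 4-[(4R)-4-benzyl-2-oxooxazolidin-3-yl]-4-oxobutanoate | COC(=O)CCC(=O)N1[C@H](Cc2ccccc2)COC1=O | intermediate
6 | methyl (3R,4R)-3-{[(4R)-4-benzyl-2-oxooxazolidin-3-yl]carbonyl}-4-hydroxy-4-[3-methoxy-4-(triisopropylsilyloxy)phenyl]butanoate | O[C@@H](c1ccc(O[Si](C(C)C)(C(C)C)C(C)C)c(OC)c1)[C@@H](CC(=O)OC)C(=O)N1[C@H](Cc2ccccc2)COC1=O | intermediate
7 | (4R)-4-benzyl-3-{[(2R,3R)-2-[3-methoxy-4-(triisopropylsilyloxy)phenyl]-5-oxotetrahydrofuran-3-yl]carbonyl}oxazolidin-2-one | O=C1C[C@@H](C(=O)N2[C@H](Cc3ccccc3)COC2=O)[C@H](c2ccc(O[Si](C(C)C)(C(C)C)C(C)C)c(OC)c2)O1 | intermediate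
8 | (2R,3R)-2-[3-methoxy-4-(triisopropylsilyloxy)phenyl]-5-oxotetrahydrofuran-3-carboxylic acid | O=C1C[C@@H](C(=O)O)[C@H](c2ccc(O[Si](C(C)C)(C(C)C)C(C)C)c(OC)c2)O1 | intermediate
9 | (4S,5R)-4-(hydroxymethyl)-5-[3-methoxy-4-(triisopropylsilyloxy)phenyl]dihydrofuran-2(3H)-one | O=C1C[C@@H](CO)[C@H](c2ccc(O[Si](C(C)C)(C(C)C)C(C)C)c(OC)c2)O1 | intermediate
10 | 3-methoxy-4-(methoxymethoxy)benzaldehyde | COCOc1ccc(C=O)cc1OC | intermediate
11 | [3-methoxy-4-(methoxymethoxy)phenyl]methanol | COCOc1ccc(CO)cc1OC | intermediate
12 | 3-methoxy-4-(methoxymethoxy)benzyl 2,2,2-trichloroacetimidate | COCOc1ccc(COC(=N)C(Cl)(Cl)Cl)cc1OC | intermediate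
13 | (4S,5R)-4-({[3-methoxy-4-(methoxymethoxy)benzyl]oxy}methyl)-5-[3-methoxy-4-(triisopropylsilyloxy)phenyl]dihydrofuran-2(3H)-one | O=C1C[C@@H](COCc2ccc(OCOC)c(OC)c2)[C@H](c2ccc(O[Si](C(C)C)(C(C)C)C(C)C)c(OC)c2)O1 | intermediate
14 | 3-(trifluoroacetyl) derivative of 13 (C3 epimers and enol form) | O=C1C(C(=O)C(F)(F)F)[C@@H](COCc2ccc(OCOC)c(OC)c2)[C@H](c2ccc(O[Si](C(C)C)(C(C)C)C(C)C)c(OC)c2)O1 | intermediate
15 | (4S,5R)-3-diazo-4-({[3-methoxy-4-(methoxymethoxy)benzyl]oxy}methyl)-5-[3-methoxy-4-(triisopropylsilyloxy)phenyl]dihydrofuran-2(3H)-one | [N-]=[N+]=C1C(=O)O[C@@H](c2ccc(O[Si](C(C)C)(C(C)C)C(C)C)c(OC)c2)[C@@H]1COCc1ccc(OCOC)c(OC)c1 | intermediate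
16 | (1S,2R,5R,6S)-6-[3-methoxy-4-(methoxymethoxy)phenyl]-2-[3-methoxy-4-(triisopropylsilyloxy)phenyl]-3,7-dioxabicyclo[3.3.0]octan-4-one | COc1cc([C@H]2OC[C@@H]3[C@H]2C(=O)O[C@H]3c2ccc(O[Si](C(C)C)(C(C)C)C(C)C)c(OC)c2)ccc1OCOC | intermediate
17 | (1S,2R,5R,6S)-2-(4-hydroxy-3-methoxyphenyl)-6-[3-methoxy-4-(methoxymethoxy)phenyl]-3,7-dioxabicyclo[3.3.0]octan-4-one | COc1cc([C@H]2OC[C@@H]3[C@H]2C(=O)O[C@H]3c2ccc(O)c(OC)c2)ccc1OCOC | intermediate
18 | 4-[(1S,2R,5R,6S)-6-[3-methoxy-4-(methoxymethoxy)phenyl]-4-oxo-3,7-dioxabicyclo[3.3.0]octan-2-yl]-2-methoxyphenyl acetate | COc1cc([C@H]2OC[C@@H]3[C@H]2C(=O)O[C@H]3c2ccc(OC(C)=O)c(OC)c2)ccc1OCOC | intermediate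
19 | 4-[(2R,3S,4S)-4-(4-hydroxy-3-methoxybenzyl)-3-(hydroxymethyl)-5-oxotetrahydrofuran-2-yl]-2-methoxyphenyl acetate | COc1cc(C[C@@H]2C(=O)O[C@@H](c3ccc(OC(C)=O)c(OC)c3)[C@@H]2CO)ccc1O | intermediate
20 | (3S,4S,5R)-3-(4-hydroxy-3-methoxybenzyl)-4-(hydroxymethyl)-5-(4-hydroxy-3-methoxyphenyl)dihydrofuran-2(3H)-one | COc1cc(C[C@@H]2C(=O)O[C@@H](c3ccc(O)c(OC)c3)[C@@H]2CO)ccc1O | target

## Step count and risks

Total step count: 14. Longest linear sequence: 10 steps (steps 2–5 and 9–14 from 3 and 4); side branches are step 1 and steps 6–8.

**Step 11 (key step).** The most likely failure is 1,2-hydride migration from the tertiary C8'–H to the carbenoid carbon, which would consume the carbenoid as a butenolide before insertion. Carbene dimerisation is a further drain if the diazo compound accumulates.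
Fallback (from 9, returning at 20): the benzyl group is introduced by enolate chemistry and C8 is corrected by kinetic protonation.
- 9 is silylated with TIPSOTf and 2,6-lutidine to the bis-silyl lactone F1.
- Aldehyde 2 is reduced with NaBH4 to the benzylic alcohol F2, which is converted by the Appel reaction (CBr4, PPh3) into the benzylic bromide F3.
- The lithium enolate of F1 (LiN(SiMe3)2, THF, −78 °C) is alkylated with F3 anti to the C8' arm, giving the trans-benzyl lactone F4.
- F4 is enolised again and protonated at −78 °C with a hindered phenol from the same, less hindered face, giving the cis-benzyl lactone F5.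
- Bu4NF buffered with AcOH removes the three silyl groups of F5 to give 20.

**Step 13.** The most likely failures are ionisation at the wrong benzylic carbon (the lactone C7'–O bond, followed by ring closure by ring A) and loss of the C8 proton from the C7 cation with unselective reprotonation, which would erode the cis relation. Acid-catalysed translactonisation of the freed alcohol is a lesser concern.
Fallback (from 18, returning at 19): hydrogenolysis over Pd/C under H2 in EtOAc cleaves the C7–O9' benzylic ether without a cation and gives the methoxymethyl-protected hydroxymethyl lactone F6. Brief CF3CO2H in CH2Cl2 with Et3SiH as scavenger then removes the acetal to give 19.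

**Step 9.** The most likely failures are self-alkylation of the very electron-rich benzyl cation on another ring A, rearrangement of the imidate to the N-benzyl amide, and acid-triggered loss of the methoxymethyl group.
Fallback (from 11 and 9, returning at 13): 11 is converted by the Appel reaction (CBr4, PPh3, CH2Cl2, 0 °C) into the benzylic bromide F7. 9 is then alkylated with F7 under Ag2O in CH2Cl2 in the dark, a neutral silver-assisted etherification that forms no free alkoxide.

**Step 4.** The most likely failures are base-induced β-elimination of the lactone carboxylate from the imide enolate (the ring opening familiar from the Stobbe condensation, favoured here by the aryl group) and attack of hydroxide on the aryl silyl ether.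
Fallback (from 7, returning at 9): the auxiliary is removed reductively with NaBH4 in THF/H2O at 0 °C, which converts the acyl oxazolidinone directly into the alcohol and bypasses 8; no new compound arises (F0).

## Further compounds

F1 | step 11 | (4S,5R)-5-[3-methoxy-4-(triisopropylsilyloxy)phenyl]-4-[(triisopropylsilyloxy)methyl]dihydrofuran-2(3H)-one | O=C1C[C@@H](CO[Si](C(C)C)(C(C)C)C(C)C)[C@H](c2ccc(O[Si](C(C)C)(C(C)C)C(C)C)c(OC)c2)O1
F2 | step 11 | [3-methoxy-4-(triisopropylsilyloxy)phenyl]methanol | COc1cc(CO)ccc1O[Si](C(C)C)(C(C)C)C(C)C
F3 | step 11 | 4-(bromomethyl)-2-methoxy-1-(triisopropylsilyloxy)benzene | COc1cc(CBr)ccc1O[Si](C(C)C)(C(C)C)C(C)C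
F4 | step 11 | (3R,4S,5R)-3-[3-methoxy-4-(triisopropylsilyloxy)benzyl]-5-[3-methoxy-4-(triisopropylsilyloxy)phenyl]-4-[(triisopropylsilyloxy)methyl]dihydrofuran-2(3H)-one | COc1cc(C[C@H]2C(=O)O[C@@H](c3ccc(O[Si](C(C)C)(C(C)C)C(C)C)c(OC)c3)[C@@H]2CO[Si](C(C)C)(C(C)C)C(C)C)ccc1O[Si](C(C)C)(C(C)C)C(C)C
F5 | step 11 | (3S,4S,5R)-3-[3-methoxy-4-(triisopropylsilyloxy)benzyl]-5-[3-methoxy-4-(triisopropylsilyloxy)phenyl]-4-[(triisopropylsilyloxy)methyl]dihydrofuran-2(3H)-one | COc1cc(C[C@@H]2C(=O)O[C@@H](c3ccc(O[Si](C(C)C)(C(C)C)C(C)C)c(OC)c3)[C@@H]2CO[Si](C(C)C)(C(C)C)C(C)C)ccc1O[Si](C(C)C)(C(C)C)C(C)C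
F6 | step 13 | 4-[(2R,3S,4S)-3-(hydroxymethyl)-4-[3-methoxy-4-(methoxymethoxy)benzyl]-5-oxotetrahydrofuran-2-yl]-2-methoxyphenyl acetate | COCOc1ccc(C[C@@H]2C(=O)O[C@@H](c3ccc(OC(C)=O)c(OC)c3)[C@@H]2CO)cc1OC
F7 | step 9 | 4-(bromomethyl)-2-methoxy-1-(methoxymethoxy)benzene | COCOc1ccc(CBr)cc1OC
F0 | step 4 | none | none
A1 | alternative 1 | ferulic acid | COc1cc(/C=C/C(=O)O)ccc1O
A2 | alternative 1 | exo,exo-2,6-bis(4-hydroxy-3-methoxyphenyl)-3,7-dioxabicyclo[3.3.0]octane-4,8-dione | COc1cc([C@@H]2OC(=O)[C@@H]3[C@H]2C(=O)O[C@H]3c2ccc(O)c(OC)c2)ccc1O
A3 | alternative 1 | (2R,3R,4S)-4-(4-hydroxy-3-methoxybenzyl)-2-(4-hydroxy-3-methoxyphenyl)-5-oxotetrahydrofuran-3-carboxylic acid | COc1cc(C[C@@H]2C(=O)O[C@@H](c3ccc(O)c(OC)c3)[C@@H]2C(=O)O)ccc1O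
A4 | alternative 2 | anti homopropargylic alcohol, tris(tert-butyldimethylsilyl) ether | O[C@@H](c1ccc(O[Si](C)(C)C(C)(C)C)c(OC)c1)[C@@H](C#Cc1ccc(O[Si](C)(C)C(C)(C)C)c(OC)c1)CO[Si](C)(C)C(C)(C)C
A5 | alternative 2 | (E)-α-benzylidene lactone, tris(tert-butyldimethylsilyl) ether | COc1cc(/C=C2/C(=O)O[C@@H](c3ccc(O[Si](C)(C)C(C)(C)C)c(OC)c3)[C@@H]2CO[Si](C)(C)C(C)(C)C)ccc1O[Si](C)(C)C(C)(C)C
A6 | alternative 3 | 2-benzylsuccinate methyl ester mono-imide | COc1cc(C[C@@H](CC(=O)N2[C@H](Cc3ccccc3)COC2=O)C(=O)OC)ccc1O[Si](C)(C)C(C)(C)C
A7 | alternative 3 | α-benzyl lactone with the acyl oxazolidinone on C8' | COc1cc(C[C@@H]2C(=O)O[C@@H](c3ccc(O[Si](C)(C)C(C)(C)C)c(OC)c3)[C@@H]2C(=O)N2[C@H](Cc3ccccc3)COC2=O)ccc1O[Si](C)(C)C(C)(C)C
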